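**Plan**

- Retrosynthesis: the 3'-OH is unmasked last from a mesylate and the C3=C4 double bond is taken back to the chroman-2-one. O1 is then excised from between C2 and C8a (retro-Baeyer–Villiger) to leave a 3-arylindan-1-one. Its C1–C7a acyl bond and its C3–C3a bond (C4–C4a of the target) are cut to give 1,2,4-trimethoxybenzene and O-mesyl isoferulic acid.
- Enabling feature: O1 of the pyranone ring bridges the carbonyl carbon C2 and the ring A carbon C8a, whose neighbour C8 carries a methoxy group. Without O1 the ring is a five-membered aryl ketone, and its ring A has exactly the substitution pattern of 1,2,4-trimethoxybenzene.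
- Forward: mesylation; acid-mediated hydroarylation joins ring A (through its C5) to the benzylic carbon; Friedel–Crafts acylation closes the five-membered carbocycle; a peracid expands it to the six-membered lactone; DDQ introduces C3=C4; hydroxide removes the mesylate.
- Stereochemistry: the target has no stereocentre. The benzylic centre made in step 2 is carried as a racemate and erased in step 5. The Z geometry of the ring-opened salt in step 6 is inherited from the lactone.

Key step: step 4

Assumption: isoferulic acid is used as the commercial E isomer, and every intermediate with a stereocentre at the benzylic carbon is handled as the racemate.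

**Route**

Step 1
Reactants: 1 isoferulic acid; 2 methanesulfonyl chloride
Product: 3 (E)-3-[4-methoxy-3-(methanesulfonyloxy)phenyl]prop-2-enoic acid
Conditions: MsCl (2.5 equiv), aq NaOH (held near pH 11), THF, 0 °C; then aq HCl to pH 2
Reagents that add atoms: methanesulfonyl chloride (compound 2), CS(=O)(=O)Cl
Why: Schotten–Baumann O-sulfonylation, in which the phenoxide is mesylated while any mixed carboxylic–sulfonic anhydride is hydrolysed back by the aqueous base, so that acidification should return the free acid with only the aryl mesylate in place.

Step 2
Reactants: 3 (E)-3-[4-methoxy-3-(methanesulfonyloxy)phenyl]prop-2-enoic acid; 4 1,2,4-trimethoxybenzene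
Product: 5 racemic 3-[4-methoxy-3-(methanesulfonyloxy)phenyl]-3-(2,4,5-trimethoxyphenyl)propanoic acid
Conditions: 4 (1.2 equiv), CF3CO2H (neat), 50 °C
Reagents that add atoms: none
Why: Brønsted-acid hydroarylation of a cinnamic acid (Friedel–Crafts alkylation), in which protonation gives a benzylic cation stabilised by the para methoxy group of ring B and the most nucleophilic carbon of 4 (C5, para to the 2-methoxy and ortho to the 4-methoxy group) captures it; the new stereocentre forms without control and is removed in step 5.

Step 3
Reactants: 5 racemic 3-[4-methoxy-3-(methanesulfonyloxy)phenyl]-3-(2,4,5-trimethoxyphenyl)propanoic acid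
Product: 6 racemic 4,6,7-trimethoxy-3-[4-methoxy-3-(methanesulfonyloxy)phenyl]indan-1-one
Conditions: P2O5 in CH3SO3H (Eaton's reagent, 7.7 wt %), rt → 40 °C; ice/water quench
Reagents that add atoms: none
Why: Intramolecular Friedel–Crafts acylation (cyclodehydration), which should close the five-membered ketone on the one free ortho carbon of ring A, activated by its neighbouring methoxy group, because ring B is deactivated by the mesylate and its ortho carbons lie meta to its methoxy group.

Step 4
Reactants: 6 racemic 4,6,7-trimethoxy-3-[4-methoxy-3-(methanesulfonyloxy)phenyl]indan-1-one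
Product: 8 racemic 5,7,8-trimethoxy-4-[4-methoxy-3-(methanesulfonyloxy)phenyl]chroman-2-one, via Criegee adduct 7 (not isolated)
Conditions: 3-chloroperbenzoic acid (1.5 equiv), CF3CO2H (1 equiv), CH2Cl2, 0 °C → rt, dark; aq Na2SO3, then aq NaHCO3
Reagents that add atoms: 3-chloroperbenzoic acid (mCPBA), O=C(OO)c1cccc(Cl)c1
Why: Baeyer–Villiger oxidation: acid-assisted addition of the peracid to the C1 carbonyl makes the future O1–C2 bond and gives Criegee adduct 7, after which the aryl carbon C7a shifts from C1 to the proximal peroxide oxygen as 3-chlorobenzoate leaves, making the O1–C8a bond. The closest known reaction type is the acid-catalysed peracid oxidation of 1-indanones and 1-tetralones to 3,4-dihydrocoumarins and their homologues with aryl migration. The six-membered lactone is not formed by a cyclisation of an open chain but by one-atom ring expansion of the five-membered ketone through this 1,2-shift. No stereocentre is created; C3 of 6 is untouched and becomes C4 of 8, still racemic. The step needs aryl rather than methylene migration and peracid attack at the ketone rather than at the arenes: the migrating sp2 carbon carries the ortho methoxy donor (C7 of 6) that stabilises the charge building up on it, whereas the primary C2 methylene migrates poorly; ring A is tempered by its carbonyl (later acyloxy) substituent and ring B by the mesylate, and mCPBA with one equivalent of CF3CO2H is preferred to CF3CO3H to keep arene hydroxylation down.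

Step 5
Reactants: 8 racemic 5,7,8-trimethoxy-4-[4-methoxy-3-(methanesulfonyloxy)phenyl]chroman-2-one
Product: 9 5,7,8-trimethoxy-4-[4-methoxy-3-(methanesulfonyloxy)phenyl]coumarin
Conditions: DDQ (2,3-dichloro-5,6-dicyano-1,4-benzoquinone, 1.5 equiv), 1,4-dioxane, reflux
Reagents that add atoms: none
Why: Quinone dehydrogenation, in which DDQ abstracts hydride from the doubly benzylic C4–H to give a cation stabilised by the 5- and 7-methoxy groups and loss of a C3 proton gives the conjugated coumarin, erasing the stereocentre.

Step 6
Reactants: 9 5,7,8-trimethoxy-4-[4-methoxy-3-(methanesulfonyloxy)phenyl]coumarin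
Product: 11 3'-hydroxy-5,7,8,4'-tetramethoxy-4-phenylcoumarin, via ring-opened tripotassium coumarinate 10 (not isolated)
Conditions: KOH (6 equiv), MeOH/H2O 4:1, 65 °C; then 2 M aq HCl to pH 1, rt
Reagents that add atoms: potassium hydroxide, [K+].[OH-] (its potassium and one carboxylate oxygen are in 10; on ring closure that oxygen is either lost as water or kept as the carbonyl oxygen of 11)
Why: Alkaline cleavage of the aryl methanesulfonate (hydroxide attack at sulfur) with concurrent saponification of the lactone to the Z-coumarinate 10, which keeps carboxylate and phenoxide cis across the double bond and should therefore relactonise spontaneously on acidification.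

**Compound list**

1 | isoferulic acid, (E)-3-(3-hydroxy-4-methoxyphenyl)prop-2-enoic acid | COc1ccc(/C=C/C(=O)O)cc1O | starting material
2 | methanesulfonyl chloride | CS(=O)(=O)Cl | starting material
3 | (E)-3-[4-methoxy-3-(methanesulfonyloxy)phenyl]prop-2-enoic acid | COc1ccc(/C=C/C(=O)O)cc1OS(C)(=O)=O | intermediate
4 | 1,2,4-trimethoxybenzene | COc1ccc(OC)c(OC)c1 | starting material
5 | racemic 3-[4-methoxy-3-(methanesulfonyloxy)phenyl]-3-(2,4,5-trimethoxyphenyl)propanoic acid | COc1ccc(C(CC(=O)O)c2cc(OC)c(OC)cc2OC)cc1OS(C)(=O)=O | intermediate
6 | racemic 4,6,7-trimethoxy-3-[4-methoxy-3-(methanesulfonyloxy)phenyl]indan-1-one | COc1ccc(C2CC(=O)c3c(OC)c(OC)cc(OC)c32)cc1OS(C)(=O)=O | intermediate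
7 | Criegee adduct of 6, 1-(3-chlorobenzoylperoxy)-1-hydroxy-4,6,7-trimethoxy-3-[4-methoxy-3-(methanesulfonyloxy)phenyl]indane (diastereomer mixture, formed in the flask in step 4) | COc1ccc(C2CC(O)(OOC(=O)c3cccc(Cl)c3)c3c(OC)c(OC)cc(OC)c32)cc1OS(C)(=O)=O | intermediate
8 | racemic 5,7,8-trimethoxy-4-[4-methoxy-3-(methanesulfonyloxy)phenyl]chroman-2-one | COc1ccc(C2CC(=O)Oc3c(OC)c(OC)cc(OC)c32)cc1OS(C)(=O)=O | intermediate
9 | 5,7,8-trimethoxy-4-[4-methoxy-3-(methanesulfonyloxy)phenyl]coumarin | COc1ccc(-c2cc(=O)oc3c(OC)c(OC)cc(OC)c23)cc1OS(C)(=O)=O | intermediate
10 | tripotassium (Z)-3-(4-methoxy-3-oxidophenyl)-3-(3,4,6-trimethoxy-2-oxidophenyl)prop-2-enoate (formed in the flask in step 6) | [K+].[K+].[K+].[O-]C(=O)/C=C(\c1c([O-])c(OC)c(OC)cc1OC)c1ccc(OC)c([O-])c1 | intermediate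
11 | 3'-hydroxy-5,7,8,4'-tetramethoxy-4-phenylcoumarin | COc1ccc(-c2cc(=O)oc3c(OC)c(OC)cc(OC)c23)cc1O | target

**Step count**

Total: 6 steps. Longest linear sequence: 6 steps (from isoferulic acid).

**Steps most likely to fail**

Step 4. The migration may go the wrong way (methylene instead of aryl shift, leading to the isochromanone), or the peracid may hydroxylate electron-rich ring A faster than it adds to the hindered, donor-conjugated ketone. The fallback sets out from acid 5 and bypasses 6. Oxidative C–O lactonisation of the 3-arylpropanoic acid with PhI(OCOCF3)2 and BF3·OEt2 in CH2Cl2/CF3CO2H at −20 °C should proceed by oxidation of ring A, ipso capture by the carboxyl group para to a methoxy group, 1,2-shift of the acyloxy group to the free ortho carbon and loss of a proton. This would make the same O1–C8a bond on the same carbon and rejoin the route at 8. No new isolable compound arises on this detour (F0).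

Step 2. The cinnamic acid, made less electron-rich by the mesylate, may protonate too sluggishly, and 4 may be alkylated twice or at more than one carbon. The fallback sets out from 3. Esterification with Boc2O and catalytic 4-(dimethylamino)pyridine in t-BuOH should give tert-butyl (E)-3-[4-methoxy-3-(methanesulfonyloxy)phenyl]prop-2-enoate F1. Hayashi–Miyaura conjugate addition of commercial 2,4,5-trimethoxyphenylboronic acid (OB(O)c1cc(OC)c(OC)cc1OC) with [Rh(OH)(cod)]2 (cod = 1,5-cyclooctadiene) in dioxane/H2O at 50 °C should then give racemic tert-butyl 3-[4-methoxy-3-(methanesulfonyloxy)phenyl]-3-(2,4,5-trimethoxyphenyl)propanoate F2, with the position of ring A fixed by the carbon–boron bond. Cleavage of the ester with CF3CO2H in CH2Cl2 at rt comes back to the route at 5.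

Step 3. The acylium ion may attack ring B, and the warm superacid may protonate ring A at its ipso carbon and expel it (retro-Friedel–Crafts dearylation) or promote intermolecular acylation. The fallback sets out from 5. Oxalyl chloride with catalytic N,N-dimethylformamide in CH2Cl2 should give racemic 3-[4-methoxy-3-(methanesulfonyloxy)phenyl]-3-(2,4,5-trimethoxyphenyl)propanoyl chloride F3. Ring closure under aprotic Lewis-acid conditions (SnCl4, CH2Cl2, −20 °C, high dilution) then comes back to the route at 6.

**Further compounds**

F0 | step 4 | none | none
F1 | step 2 | tert-butyl (E)-3-[4-methoxy-3-(methanesulfonyloxy)phenyl]prop-2-enoate | COc1ccc(/C=C/C(=O)OC(C)(C)C)cc1OS(C)(=O)=O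
F2 | step 2 | racemic tert-butyl 3-[4-methoxy-3-(methanesulfonyloxy)phenyl]-3-(2,4,5-trimethoxyphenyl)propanoate | COc1ccc(C(CC(=O)OC(C)(C)C)c2cc(OC)c(OC)cc2OC)cc1OS(C)(=O)=O
F3 | step 3 | racemic 3-[4-methoxy-3-(methanesulfonyloxy)phenyl]-3-(2,4,5-trimethoxyphenyl)propanoyl chloride | COc1ccc(C(CC(=O)Cl)c2cc(OC)c(OC)cc2OC)cc1OS(C)(=O)=O
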